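What a reading at 2.5 min sees depends on how many turnovers each step has behind it by then, so the time of reading is the yardstick here. Starting material and partner form target reversibly, target passes on to over-reaction product, protic impurity quenches starting material, second substrate draws on partner, and target with starting material gives side product.

in all of them: second substrate 0.100 M; protic impurity 0.0150 M; time 2.5 min

|  | starting material | partner | temperature | remark |
|---|---|---|---|---|
| ash | 0.050 M | 0.150 M | 40 °C | everything together at the start |
| oak | 0.050 M | 0.150 M (fed, over 2.0 min) | 40 °C | all else is in the flask from the start; the feed brings no volume worth counting |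
| maple | 0.050 M | 0.150 M (fed, over 2.0 min) |  | the addition at 10 °C, then warmed to 40 °C; the feed brings no volume worth counting |
| cedar | 0.050 M (in portions, 5, over 2.0 min) | 0.150 M | 40 °C | first portion at the start, last at 2.0 min |

- the flask with the highest share of target in target plus over-reaction product ("all alike" if they lie within 1.5 percentage points) (ash / oak / maple / cedar / all alike)
- share of target in target plus over-reaction product at the end, ash
- share of target in target plus over-reaction product at the end, oak
- share of target in target plus over-reaction product at the end, maple
- share of target in target plus over-reaction product at the end, cedar

- a species is counted by the starting material in it: one side product counts as two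
- all constants are for 40 °C and move with temperature by the activation energies and enthalpies

    starting material + target → side product (k1 = 0.013 M⁻¹ s⁻¹, Ea1 = 71.0 kJ mol⁻¹)
    starting material + partner ⇌ target (K2 = 0.83 M⁻¹, k2 = 0.27 M⁻¹ s⁻¹, Ea2 = 54.0 kJ mol⁻¹, ΔH2 = −48.0 kJ mol⁻¹)
    starting material + protic impurity → quenched substrate (k3 = 0.29 M⁻¹ s⁻¹, Ea3 = 58.0 kJ mol⁻¹)
    second substrate + partner ⇌ second product (K4 = 7.2 M⁻¹, k4 = 0.0032 M⁻¹ s⁻¹, Ea4 = 50.0 kJ mol⁻¹, ΔH4 = 16.0 kJ mol⁻¹)
    target → over-reaction product (k5 = 0.0021 s⁻¹, Ea5 = 92.0 kJ mol⁻¹)
    (constants at 40 °C)

My own ladder counts each step's first-order rate, at the charges of ash and at 40 °C, against that time, from the fastest rung down: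

exchange of target with starting material and partner, both directions: 54.9 turnovers
quench of starting material by protic impurity: 0.652 turnovers
over-reaction of target: 0.315 turnovers
side product from target with starting material: 0.0975 turnovers
second substrate with partner, forward only: 0.0720 turnovers

Because the exchange turns over far faster than target over-reacts, target is a pre-equilibrium level, with c(target) equal to the equilibrium constant times c(starting material) times c(partner), and in ash that constant times the charged partner is 0.12. Over-reaction product then grows in proportion to that level, so c(over-reaction product)/c(target) equals N, the over-reaction turnover count, which is the over-reaction constant times the time the target level has stood. The share asked for is one divided by one plus N. The count takes the level as flat, whereas the quench rung, with more turnovers than over-reaction, sinks it, so these shares lean high.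

Oak's ramp and cedar's portions both have their mean moment of entry at 1.00 min, so both flasks lose that much standing time. In maple the over-reaction constant sinks to 4.97 × 10⁻⁵ s⁻¹ during the feed at 10 °C, and the full constant acts for the last 30.0 s.

ash: N = 0.315, share 76.0%
oak: N = 0.189, share 84.1%
maple: N = 0.0690, share 93.5%
cedar: N = 0.189, share 84.1%

The highest share in this reckoning falls to maple.

The forecast named maple, with 73% for ash, 82% for oak, 93% for maple and 82% for cedar, on the ground that “over-reaction is almost frozen at 10 °C”.

The simulation gives 73.5% in ash, 83.0% in oak, 93.0% in maple and 83.3% in cedar, which puts maple first. Read at 25.0 min instead, maple stands at 19.7% and ash at 18.3%, so the gap of 20 percentage points at the asked time has become 1.4 points. Over-reaction product per target in maple at the asked time reads 0.0753, beside a count of 0.0690, which is 0.219 of the count 0.315 for ash.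

For ash read at 10 min, the count scales to 1.26 and gives a share of 44.2%. The simulation of that flask gives 38.7%, with target at 5.36% and over-reaction product at 8.48%.

The numbers of this flask are those of an exercise; what happens was integrated by code.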